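The grey run gained 0.0472 /d of the charge over its first 1.25 d, and the bench rule says that target goes with loading and with time. Carried to birch at grey's temperature, the rule gives 74.5% of the charge. Carried from the ochre run to oak's loading and time at ochre's temperature, it gives 314%, over the whole charge, so the rule has a border.

the same everywhere: substrate 0.072 M
- grey: free catalyst 0.19 mol%; temperature 75 °C; run made earlier
- ochre: free catalyst 0.33 mol%; temperature 100 °C; run made earlier
- birch: free catalyst 0.5 mol%; temperature 80 °C; time 6.0 d
- oak: free catalyst 0.25 mol%; temperature 120 °C; time 6.0 d

- grey (time / d: target / %): 0.625: 3.1; 1.25: 5.9; 1.67: 7.5; 2.50: 10.8; 3.00: 12.2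
- ochre (time / h: target / %): 2.00: 6.3; 8.00: 23.0; 12.0: 31.9; 20.0: 45.5; 25.0: 51.9

(each reading ± 0.3 percentage points)

- the analysis behind the earlier runs scatters by 0.3 percentage points, standard deviation

* the flask that ends with the higher amount of target, in percent of the substrate charged, or "neither" when 2 percentage points or less lies between them (birch / oak / neither)
* final target, as a percentage of the substrate charged, in birch
* final target, as a percentage of the substrate charged, in oak

Both runs bend, even as rate per substrate left. Between an early and a late stretch, the catalyst lost is read as the loading times the fractional fall of that rate. Grey then gives 187 and ochre 498. This is the turnover capacity, target made over catalyst lost, a ratio of two rates from which time drops out. Both are readings, and the scatter weighs heavily on them. The demand of a flask is one over its loading, and the rule stops where demand over capacity nears one. Birch, held against grey, stands at 1.07, and oak, held against ochre, at 0.803. The reckoning made here therefore puts birch short of a ceiling of 93.6% and lets oak reach its charge.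

The forecast named oak, with 58% for birch and 98% for oak, on the ground that “the loss follows time rather than product: the catalyst is dying”. The reckoning here differs in counting the loss per target made.

The flasks give oak as the higher: birch 76.4%, which is 18 percentage points above the forecast, and oak 99.6%.

    substrate + free catalyst → catalyst intermediate (k = 180 /M/h, Ea = 50.0 kJ/mol)
    substrate + catalyst intermediate → spent catalyst (k = 0.170 /M/h, Ea = 95.0 kJ/mol)
    catalyst intermediate → free catalyst + target (k = 2.20 /h, Ea = 108 kJ/mol)
    (constants at 80 °C)

In oak at 0.377 d, catalyst intermediate went on to free catalyst and target 560 times for each step to spent catalyst. By 6.00 d, oak had made 565 of target per catalyst spent, more than its demand of 400, with spent catalyst at 70.5%. A neighbour of oak, charged with 0.1 mol% of free catalyst, has a demand of 1000, more than the capacity read from the ochre run, and that reading puts its ceiling near 49.8%; this neighbour ended with spent catalyst at >99.9% and target at 34.0%.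

The numbers in the tables are simulated on assumed constants; scatter was added.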